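**Retrosynthetic overview**
1. The target is a 1-aryl-2,3-diaroyl-1,2-dihydronaphthalene with aryl (C1) and aroyl (C2) cis. The last operations are global O-debenzylation and, before it, kinetic protonation of the C2 dienolate, which sets the cis relationship.
2. The carbocycle (ring B) is the only ring made; it is closed late by intramolecular aldol condensation (C3=C4) of a 1,4-diketone onto an ortho-formyl group of ring A.
3. Key disconnection C2–C3: intermolecular crossed aldol addition of the lithium enolate of a β,β-diaryl ketone to 4-(benzyloxy)phenylglyoxal, followed by removal of the aldol oxygen, joins the two aroyl halves.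
4. C1–aryl bond: rhodium-catalysed asymmetric 1,4-addition of the pendant arylboronic acid to a chalcone, itself made by Claisen–Schmidt aldol condensation of the ring A aldehyde and 4-(benzyloxy)acetophenone.
5. Building blocks come from 5-bromo-1,2,3-trimethoxybenzene (ring A), 2,3,4-trihydroxybenzaldehyde (pendant aryl) and 1-[4-(benzyloxy)phenyl]ethanone (both aroyl groups).

Assumption 1: the SMILES is read as the (1R,2R) isomer in dihydronaphthalene numbering, which places the C1 aryl and the C2 aroyl group cis (the less stable epimer).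
Assumption 2: (S)-BINAP in step 12 follows the usual α-si-face model for (E)-enones and is checked on the first batch; the antipodal ligand is used if the sense turns out reversed.

**Route**

Step 1
Reactants: 1 5-bromo-1,2,3-trimethoxybenzene
Product: 3 6-bromo-2,3,4-trimethoxybenzaldehyde, via α-chloro ether 2 (not isolated)
Conditions: Cl2CHOMe, TiCl4, CH2Cl2, 0 °C to rt; then H2O
Reagents that add atoms: dichloromethyl methyl ether COC(Cl)Cl; water O
Why: Rieche formylation, in which the two free ring positions of 1 are equivalent and activated ortho/para by methoxy groups, so a single aldehyde forms (no stereocentre).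

Step 2
Reactants: 3 6-bromo-2,3,4-trimethoxybenzaldehyde
Product: 4 6-bromo-2,3,4-trihydroxybenzaldehyde
Conditions: BBr3 (4.5 equiv), CH2Cl2, −78 °C to rt; then H2O
Reagents that add atoms: none
Why: Lewis-acid ether cleavage (BBr3 demethylation) removes all three methyl groups while the aldehyde and aryl bromide survive, so the methyl group can be put back only on O2.

Step 3
Reactants: 4 6-bromo-2,3,4-trihydroxybenzaldehyde
Product: 5 3,4-bis(benzyloxy)-6-bromo-2-hydroxybenzaldehyde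
Conditions: BnBr (2.1 equiv), K2CO3 (2.2 equiv), DMF, rt
Reagents that add atoms: benzyl bromide BrCc1ccccc1
Why: Williamson ether synthesis, selective because the 2-OH is hydrogen-bonded to the formyl group and is the least nucleophilic oxygen, so two equivalents of benzyl bromide go to O3 and O4.

Step 4
Reactants: 5 3,4-bis(benzyloxy)-6-bromo-2-hydroxybenzaldehyde
Product: 6 3,4-bis(benzyloxy)-6-bromo-2-methoxybenzaldehyde
Conditions: MeI, K2CO3, DMF, 50 °C
Reagents that add atoms: iodomethane CI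
Why: Williamson methylation of the one remaining (chelated) phenol under slightly forcing conditions fixes the methoxy group next to the future C1.

Step 5
Reactants: 6 3,4-bis(benzyloxy)-6-bromo-2-methoxybenzaldehyde; 7 1-[4-(benzyloxy)phenyl]ethanone
Product: 9 (E)-3-[3,4-bis(benzyloxy)-6-bromo-2-methoxyphenyl]-1-[4-(benzyloxy)phenyl]prop-2-en-1-one, via aldol adduct 8 (not isolated)
Conditions: KOH, EtOH/THF, rt
Reagents that add atoms: none
Why: Claisen–Schmidt (crossed aldol) condensation of a non-enolisable aldehyde with a methyl ketone, where E1cB loss of water gives only the (E)-enone.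

Step 6
Reactants: 10 2,3,4-trihydroxybenzaldehyde
Product: 11 3,4-bis(benzyloxy)-2-hydroxybenzaldehyde
Conditions: BnBr (2.1 equiv), K2CO3 (2.2 equiv), DMF, rt
Reagents that add atoms: benzyl bromide BrCc1ccccc1
Why: Williamson ether synthesis with the same selectivity as in step 3, the chelated 2-OH staying free.

Step 7
Reactants: 11 3,4-bis(benzyloxy)-2-hydroxybenzaldehyde
Product: 12 3,4-bis(benzyloxy)-2-methoxybenzaldehyde
Conditions: MeI, K2CO3, DMF, 50 °C
Reagents that add atoms: iodomethane CI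
Why: Williamson methylation of the remaining ortho-hydroxyl.

Step 8
Reactants: 12 3,4-bis(benzyloxy)-2-methoxybenzaldehyde
Product: 14 3,4-bis(benzyloxy)-2-methoxyphenol, via aryl formate 13 (not isolated)
Conditions: mCPBA, CH2Cl2, 0 °C to rt; then K2CO3 (cat.), MeOH
Reagents that add atoms: 3-chloroperoxybenzoic acid O=C(OO)c1cccc(Cl)c1
Why: Dakin-type Baeyer–Villiger oxidation, in which the electron-rich aryl group migrates to give the formate that methanolysis cleaves, turning the formyl carbon position into a phenol with the substitution pattern fixed.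

Step 9
Reactants: 14 3,4-bis(benzyloxy)-2-methoxyphenol
Product: 15 3,4-bis(benzyloxy)-2-methoxyphenyl trifluoromethanesulfonate
Conditions: Tf2O, pyridine, CH2Cl2, 0 °C
Reagents that add atoms: trifluoromethanesulfonic anhydride O=S(=O)(OS(=O)(=O)C(F)(F)F)C(F)(F)F
Why: O-sulfonylation of the phenol gives an aryl triflate ready for cross-coupling.

Step 10
Reactants: 15 3,4-bis(benzyloxy)-2-methoxyphenyl trifluoromethanesulfonate
Product: 16 2-[3,4-bis(benzyloxy)-2-methoxyphenyl]-4,4,5,5-tetramethyl-1,3,2-dioxaborolane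
Conditions: B2pin2, PdCl2(dppf) (5 mol %), KOAc, dioxane, 90 °C
Reagents that add atoms: bis(pinacolato)diboron CC1(C)OB(OC1(C)C)B1OC(C)(C)C(C)(C)O1
Why: Miyaura borylation of an aryl triflate, which tolerates the benzyl ethers and the ortho-methoxy group.

Step 11
Reactants: 16 2-[3,4-bis(benzyloxy)-2-methoxyphenyl]-4,4,5,5-tetramethyl-1,3,2-dioxaborolane
Product: 17 [3,4-bis(benzyloxy)-2-methoxyphenyl]boronic acid
Conditions: NaIO4, NH4OAc, acetone/H2O, rt
Reagents that add atoms: water O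
Why: Hydrolysis of the boronic ester driven by periodate cleavage of the released pinacol gives the free boronic acid, which transmetalates to rhodium faster than the ester.

Step 12
Reactants: 9 (E)-3-[3,4-bis(benzyloxy)-6-bromo-2-methoxyphenyl]-1-[4-(benzyloxy)phenyl]prop-2-en-1-one; 17 [3,4-bis(benzyloxy)-2-methoxyphenyl]boronic acid
Product: 18 (3R)-3-[3,4-bis(benzyloxy)-6-bromo-2-methoxyphenyl]-3-[3,4-bis(benzyloxy)-2-methoxyphenyl]-1-[4-(benzyloxy)phenyl]propan-1-one
Conditions: [Rh(OH)((S)-BINAP)]2 (3 mol % Rh), 17 (2.5 equiv), dioxane/H2O 10:1, 50 °C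
Reagents that add atoms: none
Why: Hayashi–Miyaura asymmetric 1,4-addition (Michael-type arylation), in which the aryl–rhodium–BINAP species adds to the α-si face of the (E)-enone and so sets the diarylmethine centre (future C1) as R, the aryl bromide being inert to the rhodium catalyst.

Step 13
Reactants: 18 (3R)-3-[3,4-bis(benzyloxy)-6-bromo-2-methoxyphenyl]-3-[3,4-bis(benzyloxy)-2-methoxyphenyl]-1-[4-(benzyloxy)phenyl]propan-1-one
Product: 19 (3R)-3-[3,4-bis(benzyloxy)-6-ethenyl-2-methoxyphenyl]-3-[3,4-bis(benzyloxy)-2-methoxyphenyl]-1-[4-(benzyloxy)phenyl]propan-1-one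
Conditions: vinylboronic acid pinacol ester, PdCl2(dppf) (5 mol %), K2CO3, dioxane/H2O 4:1, 90 °C
Reagents that add atoms: vinylboronic acid pinacol ester C=CB1OC(C)(C)C(C)(C)O1
Why: Suzuki–Miyaura vinylation installs a masked formyl group (future C4) that cannot undergo a premature five-ring aldol, and the benzylic centre β to the ketone is not epimerisable.

Step 14
Reactants: 7 1-[4-(benzyloxy)phenyl]ethanone
Product: 20 2-[4-(benzyloxy)phenyl]-2-oxoacetaldehyde (isolated as the hydrate, dried to the free aldehyde by toluene azeotrope before use)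
Conditions: SeO2, dioxane/H2O, reflux
Reagents that add atoms: selenium dioxide O=[Se]=O
Why: Riley oxidation of the aryl methyl ketone to the arylglyoxal, a non-enolisable and highly electrophilic aldehyde.

Step 15
Reactants: 19 (3R)-3-[3,4-bis(benzyloxy)-6-ethenyl-2-methoxyphenyl]-3-[3,4-bis(benzyloxy)-2-methoxyphenyl]-1-[4-(benzyloxy)phenyl]propan-1-one; 20 2-[4-(benzyloxy)phenyl]-2-oxoacetaldehyde
Product: 22 2-{(R)-[3,4-bis(benzyloxy)-6-ethenyl-2-methoxyphenyl][3,4-bis(benzyloxy)-2-methoxyphenyl]methyl}-1,4-bis[4-(benzyloxy)phenyl]-3-hydroxybutane-1,4-dione (mixture of diastereomers at C2 and C3 of the butanedione), via lithium enolate 21 (not isolated)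
Conditions: LiN(SiMe3)2 (1.1 equiv), THF, −78 °C; then 20 (1.3 equiv), −78 °C; AcOH quench at −78 °C
Reagents that add atoms: none
Why: Intermolecular crossed aldol addition of a preformed lithium enolate to the aldehyde carbon of the glyoxal forms the C2–C3 bond cleanly because the electrophile cannot enolise; the two new centres form as a mixture, which is harmless since C3 is deoxygenated in step 17 and C2 is reset in step 20.

Step 16
Reactants: 22 the 3-hydroxy-1,4-diketone of step 15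
Product: 23 3-acetoxy-2-{(R)-[3,4-bis(benzyloxy)-6-ethenyl-2-methoxyphenyl][3,4-bis(benzyloxy)-2-methoxyphenyl]methyl}-1,4-bis[4-(benzyloxy)phenyl]butane-1,4-dione (diastereomer mixture)
Conditions: Ac2O, pyridine, DMAP (cat.), CH2Cl2, 0 °C
Reagents that add atoms: acetic anhydride CC(=O)OC(C)=O
Why: O-acetylation turns the aldol hydroxyl into a good leaving group α to the second ketone under conditions too weakly basic to touch the benzylic centre.

Step 17
Reactants: 23 the α-acetoxy diketone of step 16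
Product: 24 2-{(R)-[3,4-bis(benzyloxy)-6-ethenyl-2-methoxyphenyl][3,4-bis(benzyloxy)-2-methoxyphenyl]methyl}-1,4-bis[4-(benzyloxy)phenyl]butane-1,4-dione (C2 epimer mixture)
Conditions: SmI2 (2.5 equiv), THF/MeOH 4:1, −78 °C
Reagents that add atoms: none
Why: SmI2 reductive cleavage of an α-acyloxy ketone expels acetate from the ketyl and the resulting enolate is protonated by methanol, a fast, non-basic deoxygenation that leaves the other ketone, the styrene and the diarylmethine centre untouched.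

Step 18
Reactants: 24 the 1,4-diketone of step 17
Product: 26 2-{(R)-[3,4-bis(benzyloxy)-6-formyl-2-methoxyphenyl][3,4-bis(benzyloxy)-2-methoxyphenyl]methyl}-1,4-bis[4-(benzyloxy)phenyl]butane-1,4-dione, via vicinal diol 25 (not isolated)
Conditions: OsO4 (2 mol %), NaIO4 (4 equiv), 2,6-lutidine, dioxane/H2O 3:1, rt
Reagents that add atoms: osmium tetroxide O=[Os](=O)(=O)=O; sodium periodate [Na+].[O-]I(=O)(=O)=O
Why: Lemieux–Johnson oxidation (dihydroxylation then periodate cleavage) converts the vinyl group into the ring A aldehyde without affecting ketones or benzyl ethers.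

Step 19
Reactants: 26 the keto-aldehyde of step 18
Product: 28 [(1R,2S)-6,7-bis(benzyloxy)-1-[3,4-bis(benzyloxy)-2-methoxyphenyl]-8-methoxy-1,2-dihydronaphthalene-2,3-diyl]bis{[4-(benzyloxy)phenyl]methanone} (1,2-trans; major epimer), via cyclic aldol 27 (not isolated)
Conditions: pyrrolidine (0.3 equiv), AcOH (0.3 equiv), toluene, 50 °C, argon
Reagents that add atoms: none
Why: Intramolecular aldol condensation, in which only the C3 methylene can close a six-membered ring and then dehydrate irreversibly to the conjugated enone; the buffered secondary-amine catalyst avoids dienolate-mediated double-bond migration (and pyrrole formation), and any cis epimer formed is simply the product of step 20.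

Step 20
Reactants: 28 the trans-dihydronaphthalene of step 19
Product: 30 [(1R,2R)-6,7-bis(benzyloxy)-1-[3,4-bis(benzyloxy)-2-methoxyphenyl]-8-methoxy-1,2-dihydronaphthalene-2,3-diyl]bis{[4-(benzyloxy)phenyl]methanone} (1,2-cis), via potassium dienolate 29 (not isolated)
Conditions: KN(SiMe3)2 (1.05 equiv), THF, −78 °C; cannulated into AcOH (5 equiv)/THF at −78 °C; chromatography, trans epimer recycled
Reagents that add atoms: none
Why: Kinetic protonation of an enolate next to a stereocentre (Zimmerman-type): the pseudoaxial C1 aryl group shields one face of the planar C2 dienolate, so the proton arrives at the α-carbon anti to it and the aroyl group ends cis to the aryl group, setting C2 as R while C1 is not touched.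

Step 21
Reactants: 30 the cis hexabenzyl ether of step 20
Product: 31 [(1R,2R)-1-(3,4-dihydroxy-2-methoxyphenyl)-6,7-dihydroxy-8-methoxy-1,2-dihydronaphthalene-2,3-diyl]bis[(4-hydroxyphenyl)methanone] (CNP0335881.1)
Conditions: BCl3 (18 equiv), pentamethylbenzene (18 equiv), CH2Cl2, −78 °C; MeOH quench at −78 °C; reverse-phase HPLC (0.1 % HCO2H)
Reagents that add atoms: none
Why: Lewis-acid debenzylation with a non-Lewis-basic cation scavenger removes all six benzyl groups at −78 °C without base, hydrogen or heat, so the enone double bond, the two methyl ethers and the epimerisable cis C2 centre are preserved.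

**Compound list**

1 | 5-bromo-1,2,3-trimethoxybenzene | COc1cc(Br)cc(OC)c1OC | starting material
2 | 1-bromo-2-[chloro(methoxy)methyl]-3,4,5-trimethoxybenzene (racemic) | COC(Cl)c1c(Br)cc(OC)c(OC)c1OC | intermediate
3 | 6-bromo-2,3,4-trimethoxybenzaldehyde | COc1cc(Br)c(C=O)c(OC)c1OC | intermediate
4 | 6-bromo-2,3,4-trihydroxybenzaldehyde | O=Cc1c(Br)cc(O)c(O)c1O | intermediate
5 | 3,4-bis(benzyloxy)-6-bromo-2-hydroxybenzaldehyde | O=Cc1c(Br)cc(OCc2ccccc2)c(OCc2ccccc2)c1O | intermediate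
6 | 3,4-bis(benzyloxy)-6-bromo-2-methoxybenzaldehyde | COc1c(C=O)c(Br)cc(OCc2ccccc2)c1OCc1ccccc1 | intermediate
7 | 1-[4-(benzyloxy)phenyl]ethanone | CC(=O)c1ccc(OCc2ccccc2)cc1 | starting material
8 | 3-[3,4-bis(benzyloxy)-6-bromo-2-methoxyphenyl]-1-[4-(benzyloxy)phenyl]-3-hydroxypropan-1-one (racemic) | COc1c(C(O)CC(=O)c2ccc(OCc3ccccc3)cc2)c(Br)cc(OCc2ccccc2)c1OCc1ccccc1 | intermediate
9 | (E)-3-[3,4-bis(benzyloxy)-6-bromo-2-methoxyphenyl]-1-[4-(benzyloxy)phenyl]prop-2-en-1-one | COc1c(/C=C/C(=O)c2ccc(OCc3ccccc3)cc2)c(Br)cc(OCc2ccccc2)c1OCc1ccccc1 | intermediate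
10 | 2,3,4-trihydroxybenzaldehyde | O=Cc1ccc(O)c(O)c1O | starting material
11 | 3,4-bis(benzyloxy)-2-hydroxybenzaldehyde | O=Cc1ccc(OCc2ccccc2)c(OCc2ccccc2)c1O | intermediate
12 | 3,4-bis(benzyloxy)-2-methoxybenzaldehyde | COc1c(C=O)ccc(OCc2ccccc2)c1OCc1ccccc1 | intermediate
13 | 3,4-bis(benzyloxy)-2-methoxyphenyl formate | COc1c(OC=O)ccc(OCc2ccccc2)c1OCc1ccccc1 | intermediate
14 | 3,4-bis(benzyloxy)-2-methoxyphenol | COc1c(O)ccc(OCc2ccccc2)c1OCc1ccccc1 | intermediate
15 | 3,4-bis(benzyloxy)-2-methoxyphenyl trifluoromethanesulfonate | COc1c(OS(=O)(=O)C(F)(F)F)ccc(OCc2ccccc2)c1OCc1ccccc1 | intermediate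
16 | 2-[3,4-bis(benzyloxy)-2-methoxyphenyl]-4,4,5,5-tetramethyl-1,3,2-dioxaborolane | COc1c(B2OC(C)(C)C(C)(C)O2)ccc(OCc2ccccc2)c1OCc1ccccc1 | intermediate
17 | [3,4-bis(benzyloxy)-2-methoxyphenyl]boronic acid | COc1c(B(O)O)ccc(OCc2ccccc2)c1OCc1ccccc1 | intermediate
18 | (3R)-3-[3,4-bis(benzyloxy)-6-bromo-2-methoxyphenyl]-3-[3,4-bis(benzyloxy)-2-methoxyphenyl]-1-[4-(benzyloxy)phenyl]propan-1-one | COc1c(OCc2ccccc2)c(OCc2ccccc2)ccc1[C@@H](CC(=O)c1ccc(OCc2ccccc2)cc1)c1c(Br)cc(OCc2ccccc2)c(OCc2ccccc2)c1OC | intermediate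
19 | (3R)-3-[3,4-bis(benzyloxy)-6-ethenyl-2-methoxyphenyl]-3-[3,4-bis(benzyloxy)-2-methoxyphenyl]-1-[4-(benzyloxy)phenyl]propan-1-one | COc1c(OCc2ccccc2)c(OCc2ccccc2)ccc1[C@@H](CC(=O)c1ccc(OCc2ccccc2)cc1)c1c(C=C)cc(OCc2ccccc2)c(OCc2ccccc2)c1OC | intermediate
20 | 2-[4-(benzyloxy)phenyl]-2-oxoacetaldehyde | O=CC(=O)c1ccc(OCc2ccccc2)cc1 | intermediate
21 | lithium (Z)-enolate of 19 | COc1c(OCc2ccccc2)c(OCc2ccccc2)ccc1[C@@H](/C=C(\O[Li])c1ccc(OCc2ccccc2)cc1)c1c(C=C)cc(OCc2ccccc2)c(OCc2ccccc2)c1OC | intermediate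
22 | 2-{(R)-[3,4-bis(benzyloxy)-6-ethenyl-2-methoxyphenyl][3,4-bis(benzyloxy)-2-methoxyphenyl]methyl}-1,4-bis[4-(benzyloxy)phenyl]-3-hydroxybutane-1,4-dione (mixture at C2 and C3) | COc1c(OCc2ccccc2)c(OCc2ccccc2)ccc1[C@@H](C(C(O)C(=O)c1ccc(OCc2ccccc2)cc1)C(=O)c1ccc(OCc2ccccc2)cc1)c1c(C=C)cc(OCc2ccccc2)c(OCc2ccccc2)c1OC | intermediate
23 | 3-O-acetate of 22 (mixture at C2 and C3) | COc1c(OCc2ccccc2)c(OCc2ccccc2)ccc1[C@@H](C(C(OC(C)=O)C(=O)c1ccc(OCc2ccccc2)cc1)C(=O)c1ccc(OCc2ccccc2)cc1)c1c(C=C)cc(OCc2ccccc2)c(OCc2ccccc2)c1OC | intermediate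
24 | 2-{(R)-[3,4-bis(benzyloxy)-6-ethenyl-2-methoxyphenyl][3,4-bis(benzyloxy)-2-methoxyphenyl]methyl}-1,4-bis[4-(benzyloxy)phenyl]butane-1,4-dione (mixture at C2) | COc1c(OCc2ccccc2)c(OCc2ccccc2)ccc1[C@@H](C(CC(=O)c1ccc(OCc2ccccc2)cc1)C(=O)c1ccc(OCc2ccccc2)cc1)c1c(C=C)cc(OCc2ccccc2)c(OCc2ccccc2)c1OC | intermediate
25 | 1,2-diol from dihydroxylation of the vinyl group of 24 | COc1c(OCc2ccccc2)c(OCc2ccccc2)ccc1[C@@H](C(CC(=O)c1ccc(OCc2ccccc2)cc1)C(=O)c1ccc(OCc2ccccc2)cc1)c1c(C(O)CO)cc(OCc2ccccc2)c(OCc2ccccc2)c1OC | intermediate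
26 | 2-{(R)-[3,4-bis(benzyloxy)-6-formyl-2-methoxyphenyl][3,4-bis(benzyloxy)-2-methoxyphenyl]methyl}-1,4-bis[4-(benzyloxy)phenyl]butane-1,4-dione (mixture at C2) | COc1c(OCc2ccccc2)c(OCc2ccccc2)ccc1[C@@H](C(CC(=O)c1ccc(OCc2ccccc2)cc1)C(=O)c1ccc(OCc2ccccc2)cc1)c1c(C=O)cc(OCc2ccccc2)c(OCc2ccccc2)c1OC | intermediate
27 | [(1R)-6,7-bis(benzyloxy)-1-[3,4-bis(benzyloxy)-2-methoxyphenyl]-4-hydroxy-8-methoxy-1,2,3,4-tetrahydronaphthalene-2,3-diyl]bis{[4-(benzyloxy)phenyl]methanone} (mixture at C2, C3, C4) | COc1c([C@@H]2c3c(cc(OCc4ccccc4)c(OCc4ccccc4)c3OC)C(O)C(C(=O)c3ccc(OCc4ccccc4)cc3)C2C(=O)c2ccc(OCc3ccccc3)cc2)ccc(OCc2ccccc2)c1OCc1ccccc1 | intermediate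
28 | [(1R,2S)-6,7-bis(benzyloxy)-1-[3,4-bis(benzyloxy)-2-methoxyphenyl]-8-methoxy-1,2-dihydronaphthalene-2,3-diyl]bis{[4-(benzyloxy)phenyl]methanone} (1,2-trans) | COc1c([C@@H]2c3c(cc(OCc4ccccc4)c(OCc4ccccc4)c3OC)C=C(C(=O)c3ccc(OCc4ccccc4)cc3)[C@H]2C(=O)c2ccc(OCc3ccccc3)cc2)ccc(OCc2ccccc2)c1OCc1ccccc1 | intermediate
29 | potassium dienolate of 28 (C2=C(OK)Ar) | COc1c([C@@H]2c3c(cc(OCc4ccccc4)c(OCc4ccccc4)c3OC)C=C(C(=O)c3ccc(OCc4ccccc4)cc3)C2=C(O[K])c2ccc(OCc3ccccc3)cc2)ccc(OCc2ccccc2)c1OCc1ccccc1 | intermediate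
30 | [(1R,2R)-6,7-bis(benzyloxy)-1-[3,4-bis(benzyloxy)-2-methoxyphenyl]-8-methoxy-1,2-dihydronaphthalene-2,3-diyl]bis{[4-(benzyloxy)phenyl]methanone} (1,2-cis) | COc1c([C@@H]2c3c(cc(OCc4ccccc4)c(OCc4ccccc4)c3OC)C=C(C(=O)c3ccc(OCc4ccccc4)cc3)[C@@H]2C(=O)c2ccc(OCc3ccccc3)cc2)ccc(OCc2ccccc2)c1OCc1ccccc1 | intermediate
31 | [(1R,2R)-1-(3,4-dihydroxy-2-methoxyphenyl)-6,7-dihydroxy-8-methoxy-1,2-dihydronaphthalene-2,3-diyl]bis[(4-hydroxyphenyl)methanone] | COc1c([C@@H]2c3c(cc(O)c(O)c3OC)C=C(C(=O)c3ccc(O)cc3)[C@@H]2C(=O)c2ccc(O)cc2)ccc(O)c1O | target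

**Step count and risks**

Total steps: 21. Longest linear sequence: 15 steps (10 to 31 through steps 6–13 and 15–21).

Step 12 (asymmetric arylation of a β-aryl enone that carries two ortho substituents; conversion or ee may be poor). Fallback: auxiliary-controlled cuprate addition in place of catalysis, setting out from 6 and coming back at 18. A Horner–Wadsworth–Emmons reaction of 6 with diethyl {2-oxo-2-[(4S)-2-oxo-4-phenyl-1,3-oxazolidin-3-yl]ethyl}phosphonate (LiCl, iPr2NEt, MeCN) gives (4S)-3-[(2E)-3-[3,4-bis(benzyloxy)-6-bromo-2-methoxyphenyl]prop-2-enoyl]-4-phenyl-1,3-oxazolidin-2-one F1. Boronic acid 17 is converted with CuBr2 (MeOH/H2O, 80 °C) into 1,2-bis(benzyloxy)-4-bromo-3-methoxybenzene F2. The Grignard reagent of F2 (Mg, THF) is added with CuBr·SMe2 (THF/Me2S, −40 °C) to the chelated F1 from the face opposite the 4-phenyl group to give (4S)-3-[(3R)-3-[3,4-bis(benzyloxy)-6-bromo-2-methoxyphenyl]-3-[3,4-bis(benzyloxy)-2-methoxyphenyl]propanoyl]-4-phenyl-1,3-oxazolidin-2-one F3, which is freed of its minor diastereomer by crystallisation or chromatography. MeNH(OMe)·HCl/AlMe3 turns F3 into (3R)-3-[3,4-bis(benzyloxy)-6-bromo-2-methoxyphenyl]-3-[3,4-bis(benzyloxy)-2-methoxyphenyl]-N-methoxy-N-methylpropanamide F4, and 4-(benzyloxy)phenylmagnesium bromide (THF, 0 °C) then gives 18.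

Step 20 (substrate-controlled kinetic protonation; the cis:trans ratio may be modest). Fallback: reagent-controlled protonation of an isolated silyl enol ether, setting out from 28 and coming back at 30. The dienolate from 28 (KN(SiMe3)2, THF, −78 °C) is trapped with Me3SiCl to give the trimethylsilyl dienol ether F5. F5 is then protonated at −78 °C in toluene with a stoichiometric BINOL·SnCl4 complex (both BINOL antipodes screened, the matched one kept), so that the chiral acid and the C1 aryl group together direct the proton to the face that gives 30.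

Step 21 (six-fold debenzylation with BCl3 may epimerise the cis C2 centre or attack a methyl ether). Fallback: swap the protecting groups before the stereocentre is set, so that the last step is a mild fluoride desilylation, setting out from 28 and coming back at 31. BCl3/pentamethylbenzene on the robust trans compound 28 gives the trans hexaphenol [(1R,2S)-1-(3,4-dihydroxy-2-methoxyphenyl)-6,7-dihydroxy-8-methoxy-1,2-dihydronaphthalene-2,3-diyl]bis[(4-hydroxyphenyl)methanone] F6. tBuMe2SiCl/imidazole (DMF) gives the trans hexakis(tert-butyldimethylsilyl) ether F7. Kinetic protonation as in step 20 (KN(SiMe3)2, THF, −78 °C; AcOH) gives the cis hexakis(tert-butyldimethylsilyl) ether F8. Et3N·3HF (MeCN, 0 °C) then releases 31 under nearly neutral conditions.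

**Further compounds**

F1 | step 12 | (4S)-3-[(2E)-3-[3,4-bis(benzyloxy)-6-bromo-2-methoxyphenyl]prop-2-enoyl]-4-phenyl-1,3-oxazolidin-2-one | COc1c(/C=C/C(=O)N2C(=O)OC[C@@H]2c2ccccc2)c(Br)cc(OCc2ccccc2)c1OCc1ccccc1
F2 | step 12 | 1,2-bis(benzyloxy)-4-bromo-3-methoxybenzene | COc1c(Br)ccc(OCc2ccccc2)c1OCc1ccccc1
F3 | step 12 | (4S)-3-[(3R)-3-[3,4-bis(benzyloxy)-6-bromo-2-methoxyphenyl]-3-[3,4-bis(benzyloxy)-2-methoxyphenyl]propanoyl]-4-phenyl-1,3-oxazolidin-2-one | COc1c(OCc2ccccc2)c(OCc2ccccc2)ccc1[C@@H](CC(=O)N1C(=O)OC[C@@H]1c1ccccc1)c1c(Br)cc(OCc2ccccc2)c(OCc2ccccc2)c1OC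
F4 | step 12 | (3R)-3-[3,4-bis(benzyloxy)-6-bromo-2-methoxyphenyl]-3-[3,4-bis(benzyloxy)-2-methoxyphenyl]-N-methoxy-N-methylpropanamide | COc1c(OCc2ccccc2)c(OCc2ccccc2)ccc1[C@@H](CC(=O)N(C)OC)c1c(Br)cc(OCc2ccccc2)c(OCc2ccccc2)c1OC
F5 | step 20 | trimethylsilyl dienol ether of 28 (enol ether geometry not defined) | COc1c([C@@H]2c3c(cc(OCc4ccccc4)c(OCc4ccccc4)c3OC)C=C(C(=O)c3ccc(OCc4ccccc4)cc3)C2=C(O[Si](C)(C)C)c2ccc(OCc3ccccc3)cc2)ccc(OCc2ccccc2)c1OCc1ccccc1
F6 | step 21 | [(1R,2S)-1-(3,4-dihydroxy-2-methoxyphenyl)-6,7-dihydroxy-8-methoxy-1,2-dihydronaphthalene-2,3-diyl]bis[(4-hydroxyphenyl)methanone] (trans hexaphenol) | COc1c([C@@H]2c3c(cc(O)c(O)c3OC)C=C(C(=O)c3ccc(O)cc3)[C@H]2C(=O)c2ccc(O)cc2)ccc(O)c1O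
F7 | step 21 | trans (1R,2S) hexakis(tert-butyldimethylsilyl) ether of F6 | COc1c([C@@H]2c3c(cc(O[Si](C)(C)C(C)(C)C)c(O[Si](C)(C)C(C)(C)C)c3OC)C=C(C(=O)c3ccc(O[Si](C)(C)C(C)(C)C)cc3)[C@H]2C(=O)c2ccc(O[Si](C)(C)C(C)(C)C)cc2)ccc(O[Si](C)(C)C(C)(C)C)c1O[Si](C)(C)C(C)(C)C
F8 | step 21 | cis (1R,2R) hexakis(tert-butyldimethylsilyl) ether of 31 | COc1c([C@@H]2c3c(cc(O[Si](C)(C)C(C)(C)C)c(O[Si](C)(C)C(C)(C)C)c3OC)C=C(C(=O)c3ccc(O[Si](C)(C)C(C)(C)C)cc3)[C@@H]2C(=O)c2ccc(O[Si](C)(C)C(C)(C)C)cc2)ccc(O[Si](C)(C)C(C)(C)C)c1O[Si](C)(C)C(C)(C)C
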